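**Retrosynthetic overview**
- The diarylmethane is cut at the CH2–C(ring A) bond: Michael addition of the ring A acylphloroglucinol to an ortho-quinone methide of ring B, released from a ring B Mannich base.
- Ring B Mannich base ⇐ 2,6-dihydroxy-4-methoxy-3-methylacetophenone ⇐ selective 4-O-methylation ⇐ Friedel–Crafts acetylation of 2-methylphloroglucinol.
- Ring A partner ⇐ mono-C-prenylation of phlorobutyrophenone ⇐ Friedel–Crafts butanoylation of phloroglucinol.
- No ring is built: both benzene rings are bought (ring A as phloroglucinol, ring B as 2-methylphloroglucinol); the route is convergent, 6 steps.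

Assumption: the target has no stereocentre and no stereogenic double bond, so it is achiral and no enantiocontrol is needed.

**Route**

Step 1
Reactants: 1 benzene-1,3,5-triol (phloroglucinol, anhydrous)
Product: 2 1-(2,4,6-trihydroxyphenyl)butan-1-one
Conditions: butanoyl chloride (1.05 equiv), AlCl3 (3.5 equiv), PhNO2/CH2Cl2, 0 °C → 50 °C; ice/2 M HCl
Reagents that add atoms: butanoyl chloride, CCCC(=O)Cl
Why: Friedel–Crafts C-acylation of the very electron-rich triol stops at the mono-ketone because the first acyl group deactivates the ring.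

Step 2
Reactants: 2 1-(2,4,6-trihydroxyphenyl)butan-1-one
Product: 3 1-[2,4,6-trihydroxy-3-(3-methylbut-2-en-1-yl)phenyl]butan-1-one
Conditions: prenyl bromide (1.0 equiv), 10% aq. KOH (2 equiv), 0 °C, 2 h; 1 M HCl to pH 3
Reagents that add atoms: 1-bromo-3-methylbut-2-ene (prenyl bromide), CC(C)=CCBr
Why: In water the solvated phenolate oxygen is shielded, so the ambident anion is alkylated at ring carbon (SN2 C-prenylation), and the two free ring positions of 2 are equivalent, so only one mono-prenyl isomer can form.

Step 3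
Reactants: 4 2-methylbenzene-1,3,5-triol (2,4,6-trihydroxytoluene)
Product: 5 1-(2,4,6-trihydroxy-3-methylphenyl)ethan-1-one
Conditions: AcCl (1.05 equiv), AlCl3 (3.5 equiv), PhNO2/CH2Cl2, 0 °C → rt; ice/2 M HCl
Reagents that add atoms: acetyl chloride, CC(=O)Cl
Why: Friedel–Crafts acylation at one of the two equivalent free positions of 4 gives a single ketone, and the acyl group prevents a second acylation.

Step 4
Reactants: 5 1-(2,4,6-trihydroxy-3-methylphenyl)ethan-1-one
Product: 6 1-(2,6-dihydroxy-4-methoxy-3-methylphenyl)ethan-1-one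
Conditions: Me2SO4 (1.0 equiv), K2CO3 (1.0 equiv), acetone, rt, 12 h
Reagents that add atoms: dimethyl sulfate, COS(=O)(=O)OC
Why: The 4-OH is the most acidic hydroxyl and the only one not hydrogen-bonded to the ketone, so one equivalent of the hard electrophile under weak base gives the para methyl ether (Williamson-type O-methylation).

Step 5
Reactants: 6 1-(2,6-dihydroxy-4-methoxy-3-methylphenyl)ethan-1-one
Product: 7 1-{3-[(dimethylamino)methyl]-2,6-dihydroxy-4-methoxy-5-methylphenyl}ethan-1-one
Conditions: Eschenmoser's salt (1.1 equiv), K2CO3 (1.1 equiv), CH2Cl2, 0 °C → rt, 6 h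
Reagents that add atoms: dimethyl(methylidene)ammonium iodide (Eschenmoser's salt), C=[N+](C)C.[I-]
Why: Mannich reaction of the phenolate with a preformed iminium ion at the only remaining ring CH; no free formaldehyde is present, so the symmetrical methylene-bis dimer is avoided.

Step 6
Reactants: 7 1-{3-[(dimethylamino)methyl]-2,6-dihydroxy-4-methoxy-5-methylphenyl}ethan-1-one; 3 1-[2,4,6-trihydroxy-3-(3-methylbut-2-en-1-yl)phenyl]butan-1-one
Product: 9 1-[3-[(3-acetyl-2,4-dihydroxy-6-methoxy-5-methylphenyl)methyl]-2,4,6-trihydroxy-5-(3-methylbut-2-en-1-yl)phenyl]butan-1-one, via ortho-quinone methide 8 (not isolated)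
Conditions: 7 (1.0 equiv), 3 (1.2 equiv), degassed 1,4-dioxane, 95 °C, N2 sweep, 4–6 h; cold 0.5 M HCl wash, chromatography
Reagents that add atoms: none
Why: Thermal loss of Me2NH from the ortho-hydroxybenzylamine gives the acyl-stabilised ortho-quinone methide 8, to which the amine-generated phenolate of 3 adds through its only free ring carbon in an intermolecular Michael addition, and tautomerisation then re-aromatises both rings.

**Compound list**
1 | benzene-1,3,5-triol (phloroglucinol) | Oc1cc(O)cc(O)c1 | starting material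
2 | 1-(2,4,6-trihydroxyphenyl)butan-1-one | CCCC(=O)c1c(O)cc(O)cc1O | intermediate
3 | 1-[2,4,6-trihydroxy-3-(3-methylbut-2-en-1-yl)phenyl]butan-1-one | CCCC(=O)c1c(O)cc(O)c(CC=C(C)C)c1O | intermediate
4 | 2-methylbenzene-1,3,5-triol (2,4,6-trihydroxytoluene) | Cc1c(O)cc(O)cc1O | starting material
5 | 1-(2,4,6-trihydroxy-3-methylphenyl)ethan-1-one | CC(=O)c1c(O)cc(O)c(C)c1O | intermediate
6 | 1-(2,6-dihydroxy-4-methoxy-3-methylphenyl)ethan-1-one | CC(=O)c1c(O)cc(OC)c(C)c1O | intermediate
7 | 1-{3-[(dimethylamino)methyl]-2,6-dihydroxy-4-methoxy-5-methylphenyl}ethan-1-one | CC(=O)c1c(O)c(C)c(OC)c(CN(C)C)c1O | intermediate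
8 | 2-acetyl-3-hydroxy-5-methoxy-4-methyl-6-methylidenecyclohexa-2,4-dien-1-one (ortho-quinone methide, formed in the flask) | CC(=O)C1=C(O)C(C)=C(OC)C(=C)C1=O | intermediate
9 | 1-[3-[(3-acetyl-2,4-dihydroxy-6-methoxy-5-methylphenyl)methyl]-2,4,6-trihydroxy-5-(3-methylbut-2-en-1-yl)phenyl]butan-1-one | CCCC(=O)c1c(O)c(CC=C(C)C)c(O)c(Cc2c(O)c(C(C)=O)c(O)c(C)c2OC)c1O | target

**Totals**
Total step count: 6.
Longest linear sequence: 4 steps (steps 3, 4, 5, 6; 4 → 5 → 6 → 7 → 9).

**Steps most likely to fail, with fallbacks**

Step 2 (mono-C-prenylation). The risk is over-alkylation (3,5-di-C-prenyl and geminal di-C-prenyl products) and some O-prenylation, which lowers the yield of 3. The fallback sets out from 2 and comes back at 3. Mitsunobu etherification of the non-chelated 4-OH of 2 with 3-methylbut-2-en-1-ol (PPh3, DIAD, THF, 0 °C) gives the aryl prenyl ether 1-{2,6-dihydroxy-4-[(3-methylbut-2-en-1-yl)oxy]phenyl}butan-1-one F1. A [1,3] oxygen-to-carbon prenyl shift over activated magnesium silicate MgSiO3 (Florisil grade) in toluene at 100 °C then moves the prenyl group to the neighbouring ring carbon. The two ortho carbons are equivalent, so the product is 3.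

Step 4 (regioselective mono-O-methylation). The risk is methylation at a chelated hydroxyl or double methylation. The fallback sets out from 5 and comes back at 6. Exhaustive O-methylation (excess Me2SO4, K2CO3, acetone, reflux) gives 1-(2,4,6-trimethoxy-3-methylphenyl)ethan-1-one F2. Excess BCl3 (CH2Cl2, 0 °C → rt) then cleaves only the two methyl ethers ortho to the acetyl group, which can chelate boron to the ketone oxygen, and leaves the para methoxy group, giving 6.

Step 6 (quinone methide generation and cross-coupling). The risk is slow release of 8, or retro-Michael exchange of the methylene bridge at 95 °C giving symmetrical dimers. The fallback swaps the roles of the two rings; it sets out from 3 and comes back at 9. Mannich reaction of 3 with Eschenmoser's salt (K2CO3, CH2Cl2, 0 °C → rt) gives 1-{3-[(dimethylamino)methyl]-2,4,6-trihydroxy-5-(3-methylbut-2-en-1-yl)phenyl}butan-1-one F3. Warming F3 with 6 in dioxane at 60–80 °C releases the more electrophilic quinone methide 2-butanoyl-3,5-dihydroxy-4-(3-methylbut-2-en-1-yl)-6-methylidenecyclohexa-2,4-dien-1-one F4 (not isolated). The phenolate of 6 captures F4 at its only free ring carbon to give 9.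

**Further compounds**
F1 | step 2 | 1-{2,6-dihydroxy-4-[(3-methylbut-2-en-1-yl)oxy]phenyl}butan-1-one | CCCC(=O)c1c(O)cc(OCC=C(C)C)cc1O
F2 | step 4 | 1-(2,4,6-trimethoxy-3-methylphenyl)ethan-1-one | CC(=O)c1c(OC)c(C)c(OC)cc1OC
F3 | step 6 | 1-{3-[(dimethylamino)methyl]-2,4,6-trihydroxy-5-(3-methylbut-2-en-1-yl)phenyl}butan-1-one | CCCC(=O)c1c(O)c(CC=C(C)C)c(O)c(CN(C)C)c1O
F4 | step 6 | 2-butanoyl-3,5-dihydroxy-4-(3-methylbut-2-en-1-yl)-6-methylidenecyclohexa-2,4-dien-1-one | CCCC(=O)C1=C(O)C(CC=C(C)C)=C(O)C(=C)C1=O
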